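**Strategy.** The route rests on cutting the C4–C4a bond of the flavanone. The C4 carbonyl carbon of ring C is attached directly to C4a of ring A, so it can be carried as an exocyclic C4=CH2 group: a ketone equivalent that cannot enolise, which keeps C3 from epimerising and O1–C2 from opening. One intramolecular Heck reaction of an aryl iodide onto a vinyl group forms C4–C4a, closes ring C and leaves that methylene. The precursor is an enantiopure anti ether: a ring-A 2-iodophenol bound through O1 to the benzylic carbon (C2, bearing ring B) of a 2-methoxybut-3-enyl chain, with C2 and C3 already set by Brown methoxyallylboration and an inverting Mitsunobu etherification.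

Key step: step 7

Remark: the target SMILES is read as the (2R,3R)-2,3-trans flavanonol; the syn alcohol needed before the inverting etherification is therefore (1S,2S), the label (1R,2S) belonging to the anti aryl ether, and C3 changes label from S (4-methylidene) to R (4-ketone) only because the CIP rank of C4 changes.

**Route**

Step 1
Reactants: 1 syringaldehyde (4-hydroxy-3,5-dimethoxybenzaldehyde)
Product: 2 4-(benzyloxy)-3,5-dimethoxybenzaldehyde
Conditions: BnBr, K2CO3, DMF, 60 °C
Reagents that add atoms: benzyl bromide, BrCc1ccccc1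
Why: Williamson O-benzylation of the only acidic OH (phenoxide SN2 on benzyl bromide) is routine for this aldehyde and creates no stereocentre.

Step 2
Reactants: 2 4-(benzyloxy)-3,5-dimethoxybenzaldehyde
Product: 4 4-(benzyloxy)-3,5-dimethoxyphenol, via aryl formate 3 (not isolated)
Conditions: mCPBA, CH2Cl2, 0 °C → rt; then K2CO3 (cat.), MeOH, rt
Reagents that add atoms: 3-chloroperoxybenzoic acid (mCPBA), OOC(=O)c1cccc(Cl)c1
Why: Baeyer–Villiger (Dakin-type) oxidation, in which the electron-rich aryl group migrates in preference to hydride in the peracid adduct to give formate 3, which mild methanolysis cleaves to the phenol.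

Step 3
Reactants: 4 4-(benzyloxy)-3,5-dimethoxyphenol
Product: 5 4-(benzyloxy)-2-iodo-3,5-dimethoxyphenol
Conditions: NIS (1.0 equiv), MeCN, −20 → 0 °C, dark
Reagents that add atoms: N-iodosuccinimide, O=C1CCC(=O)N1I
Why: Electrophilic aromatic iodination ortho to the free OH, where the two open positions are equivalent by symmetry so only one mono-iodide can form, with one equivalent of NIS at low temperature limiting di-iodination.

Step 4
Reactants: 6 2,3-dihydroxy-4-methoxybenzaldehyde
Product: 7 2,3-bis(benzyloxy)-4-methoxybenzaldehyde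
Conditions: BnBr (2.4 equiv), K2CO3, DMF, 60 °C
Reagents that add atoms: benzyl bromide, BrCc1ccccc1
Why: Double Williamson etherification of both phenolic OH groups, the aldehyde being inert to K2CO3 and BnBr.

Step 5
Reactants: 8 allyl methyl ether; 7 2,3-bis(benzyloxy)-4-methoxybenzaldehyde
Product: 13 (1S,2S)-1-[2,3-bis(benzyloxy)-4-methoxyphenyl]-2-methoxybut-3-en-1-ol, via Z-methoxyallyllithium 9 (not isolated), via lithium methoxyborate 10 (not isolated), via Z-methoxyallylborane 11 (not isolated), via borinate ester 12 (not isolated)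
Conditions: s-BuLi, THF, −78 °C; (+)-Ipc2BOMe [from (−)-α-pinene], −78 °C; BF3·OEt2, then aldehyde 7, −78 °C → rt; NaOH, H2O2, H2O
Reagents that add atoms: none
Why: Brown γ-alkoxyallylboration, in which kinetic deprotonation of 8 gives the chelated Z-allyllithium 9, boron capture and BF3-induced loss of methoxide give Z-allylborane 11, and addition to 7 through a closed chair (Zimmerman–Traxler) transition state with the Z-methoxy group axial sets the syn C1/C2 relationship while the isopinocampheyl groups of the (−)-α-pinene series select the aldehyde face leading to the (1S,2S) enantiomer, oxidative work-up then freeing the alcohol from borinate 12.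

Step 6
Reactants: 13 (1S,2S)-1-[2,3-bis(benzyloxy)-4-methoxyphenyl]-2-methoxybut-3-en-1-ol; 5 4-(benzyloxy)-2-iodo-3,5-dimethoxyphenol
Product: 14 2-(benzyloxy)-5-{[(1R,2S)-1-[2,3-bis(benzyloxy)-4-methoxyphenyl]-2-methoxybut-3-en-1-yl]oxy}-4-iodo-1,3-dimethoxybenzene (anti ether)
Conditions: PPh3, DIAD, toluene, 0 °C → rt
Reagents that add atoms: none
Why: Mitsunobu etherification, in which the acidic iodophenol displaces the alkoxyphosphonium ion of 13 by SN2 with inversion at the benzylic carbon (1S → 1R, syn alcohol → anti ether), the apolar solvent, low temperature and the inductively destabilising β-methoxy group working against ionisation.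

Step 7
Reactants: 14 2-(benzyloxy)-5-{[(1R,2S)-1-[2,3-bis(benzyloxy)-4-methoxyphenyl]-2-methoxybut-3-en-1-yl]oxy}-4-iodo-1,3-dimethoxybenzene
Product: 15 (2R,3S)-6-(benzyloxy)-2-[2,3-bis(benzyloxy)-4-methoxyphenyl]-3,5,7-trimethoxy-4-methylidenechromane (2,3-trans)
Conditions: Pd(OAc)2 (10 mol %), PPh3 (30 mol %), Ag2CO3 (2 equiv), degassed MeCN, 80 °C
Reagents that add atoms: none
Why: Intramolecular Mizoroki–Heck reaction: Pd(OAc)2 (divalent palladium) is reduced by PPh3 to zerovalent palladium, which inserts into the C4a–I bond of ring A, syn carbopalladation of the pendant vinyl group joins C4a to the internal alkene carbon C4, and syn β-hydride elimination of the single hydrogen on C4 releases the exocyclic C4=CH2 alkene. The closest known reaction type is the Heck cyclisation of 2-halophenyl homoallyl ethers to 4-methylenechromans. Ring C (O1–C2–C3–C4–C4a–C8a) is closed in the 6-exo-trig mode. No stereocentre is created, and C2 and C3, set in steps 5 and 6, are carried through because the medium is neither acidic nor strongly basic and no carbonyl is present. The step needs exo rather than 7-endo closure, which the three-atom O1–C2–C3 tether enforces, and it needs the alkene to stay exocyclic, which Ag2CO3 secures by removing iodide and HI so that the palladium hydride is quenched before it can re-add and move the double bond to C3=C4.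

Step 8
Reactants: 15 (2R,3S)-6-(benzyloxy)-2-[2,3-bis(benzyloxy)-4-methoxyphenyl]-3,5,7-trimethoxy-4-methylidenechromane
Product: 17 (2R,3R)-6-(benzyloxy)-2-[2,3-bis(benzyloxy)-4-methoxyphenyl]-3,5,7-trimethoxychroman-4-one, via diol 16 (not isolated)
Conditions: OsO4 (cat.), NaIO4, 2,6-lutidine, 1,4-dioxane/H2O, rt
Reagents that add atoms: osmium tetroxide, O=[Os](=O)(=O)=O (delivers the C4 oxygen); sodium periodate, [Na+].[O-]I(=O)(=O)=O (restores it)
Why: Lemieux–Johnson oxidation, in which osmylation of the only alkene gives diol 16 and NaIO4 cleaves it to the aryl ketone and formaldehyde, the 2,6-lutidine buffer keeping the now enolisable C3 (already the more stable trans arrangement) undisturbed.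

Step 9
Reactants: 17 (2R,3R)-6-(benzyloxy)-2-[2,3-bis(benzyloxy)-4-methoxyphenyl]-3,5,7-trimethoxychroman-4-one
Product: 18 (2R,3R)-2-(2,3-dihydroxy-4-methoxyphenyl)-5,6-dihydroxy-3,7-dimethoxychroman-4-one (CNP0075602.1)
Conditions: BCl3 (excess), C6HMe5, CH2Cl2, −78 → 0 °C; then MeOH/H2O
Reagents that add atoms: none
Why: BCl3-mediated ether cleavage, in which the three aryl benzyl ethers are cleaved at low temperature with pentamethylbenzene trapping the benzyl cations, and the 5-methoxy group alone among the methyl ethers is cleaved because BCl3 sits in a six-membered chelate between O5 and the C4 carbonyl, which should leave the 3-, 7- and 4'-methoxy groups and both stereocentres untouched.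

**Compound list**

1 | syringaldehyde (4-hydroxy-3,5-dimethoxybenzaldehyde) | COc1cc(C=O)cc(OC)c1O | starting material
2 | 4-(benzyloxy)-3,5-dimethoxybenzaldehyde | COc1cc(C=O)cc(OC)c1OCc1ccccc1 | intermediate
3 | 4-(benzyloxy)-3,5-dimethoxyphenyl formate | COc1cc(OC=O)cc(OC)c1OCc1ccccc1 | intermediate (not isolated)
4 | 4-(benzyloxy)-3,5-dimethoxyphenol | COc1cc(O)cc(OC)c1OCc1ccccc1 | intermediate
5 | 4-(benzyloxy)-2-iodo-3,5-dimethoxyphenol | COc1cc(O)c(I)c(OC)c1OCc1ccccc1 | intermediate
6 | 2,3-dihydroxy-4-methoxybenzaldehyde | COc1ccc(C=O)c(O)c1O | starting material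
7 | 2,3-bis(benzyloxy)-4-methoxybenzaldehyde | COc1ccc(C=O)c(OCc2ccccc2)c1OCc1ccccc1 | intermediate
8 | allyl methyl ether (3-methoxyprop-1-ene) | COCC=C | starting material
9 | (Z)-(3-methoxyprop-2-en-1-yl)lithium | [Li]C/C=C\OC | intermediate (not isolated)
10 | lithium [(Z)-3-methoxyprop-2-en-1-yl](methoxy)bis(isopinocampheyl)borate, isopinocampheyl groups of the (−)-α-pinene series | [Li+].CO/C=C\C[B-](OC)([C@H]1C[C@H]2C[C@@H]([C@@H]1C)C2(C)C)[C@H]1C[C@H]2C[C@@H]([C@@H]1C)C2(C)C | intermediate (not isolated)
11 | [(Z)-3-methoxyprop-2-en-1-yl]bis(isopinocampheyl)borane, same isopinocampheyl series | CO/C=C\CB([C@H]1C[C@H]2C[C@@H]([C@@H]1C)C2(C)C)[C@H]1C[C@H]2C[C@@H]([C@@H]1C)C2(C)C | intermediate (not isolated)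
12 | (1S,2S)-1-[2,3-bis(benzyloxy)-4-methoxyphenyl]-2-methoxybut-3-en-1-yl bis(isopinocampheyl)borinate | COc1ccc([C@H](OB([C@H]2C[C@H]3C[C@@H]([C@@H]2C)C3(C)C)[C@H]2C[C@H]3C[C@@H]([C@@H]2C)C3(C)C)[C@@H](OC)C=C)c(OCc2ccccc2)c1OCc1ccccc1 | intermediate (not isolated)
13 | (1S,2S)-1-[2,3-bis(benzyloxy)-4-methoxyphenyl]-2-methoxybut-3-en-1-ol (syn) | COc1ccc([C@H](O)[C@@H](OC)C=C)c(OCc2ccccc2)c1OCc1ccccc1 | intermediate
14 | 2-(benzyloxy)-5-{[(1R,2S)-1-[2,3-bis(benzyloxy)-4-methoxyphenyl]-2-methoxybut-3-en-1-yl]oxy}-4-iodo-1,3-dimethoxybenzene (anti ether) | COc1ccc([C@@H](Oc2cc(OC)c(OCc3ccccc3)c(OC)c2I)[C@@H](OC)C=C)c(OCc2ccccc2)c1OCc1ccccc1 | intermediate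
15 | (2R,3S)-6-(benzyloxy)-2-[2,3-bis(benzyloxy)-4-methoxyphenyl]-3,5,7-trimethoxy-4-methylidenechromane (2,3-trans) | COc1ccc([C@H]2Oc3cc(OC)c(OCc4ccccc4)c(OC)c3C(=C)[C@@H]2OC)c(OCc2ccccc2)c1OCc1ccccc1 | intermediate
16 | (2R,3R)-6-(benzyloxy)-2-[2,3-bis(benzyloxy)-4-methoxyphenyl]-4-(hydroxymethyl)-3,5,7-trimethoxychroman-4-ol (C4 configuration left open) | COc1ccc([C@H]2Oc3cc(OC)c(OCc4ccccc4)c(OC)c3C(O)(CO)[C@@H]2OC)c(OCc2ccccc2)c1OCc1ccccc1 | intermediate (not isolated)
17 | (2R,3R)-6-(benzyloxy)-2-[2,3-bis(benzyloxy)-4-methoxyphenyl]-3,5,7-trimethoxychroman-4-one | COc1ccc([C@H]2Oc3cc(OC)c(OCc4ccccc4)c(OC)c3C(=O)[C@@H]2OC)c(OCc2ccccc2)c1OCc1ccccc1 | intermediate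
18 | (2R,3R)-2-(2,3-dihydroxy-4-methoxyphenyl)-5,6-dihydroxy-3,7-dimethoxychroman-4-one (2,3-trans) | COc1ccc([C@H]2Oc3cc(OC)c(O)c(O)c3C(=O)[C@@H]2OC)c(O)c1O | target

**Step count**

Total steps: 9. Longest linear sequence: 7 steps (steps 1, 2, 3, 6, 7, 8, 9, from syringaldehyde); the ring-B branch (steps 4 and 5) joins at step 6.

**Steps most likely to fail**

Step 7 (key step). The palladium hydride formed after β-hydride elimination may re-add and walk the double bond into ring C, giving a C3=C4 enol ether and erasing C3. Oxidative addition at the electron-rich, doubly ortho-substituted C4a–I bond may also be slow, so that direct arylation of ring B or reduction of the C–I bond competes. The fallback makes the same C4–C4a bond by carbonyl addition instead of alkene insertion. It sets out from 14, whose vinyl group is cleaved (OsO4 cat., NaIO4, 2,6-lutidine, dioxane/H2O, rt) to (2R,3R)-3-[4-(benzyloxy)-2-iodo-3,5-dimethoxyphenoxy]-3-[2,3-bis(benzyloxy)-4-methoxyphenyl]-2-methoxypropanal F1. An intramolecular Nozaki–Hiyama–Kishi reaction (CrCl2, NiCl2 cat., DMF, rt) should then add C4a to the aldehyde carbon under non-basic conditions and give (2R,3S)-6-(benzyloxy)-2-[2,3-bis(benzyloxy)-4-methoxyphenyl]-3,5,7-trimethoxychroman-4-ol F2 as a mixture of C4 epimers. Both epimers are oxidised (Dess–Martin periodinane, NaHCO3, CH2Cl2, rt) to ketone 17, where the route is rejoined and step 8 is no longer needed.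

Step 6. The alkoxyphosphonium ion may ionise at the electron-rich benzylic carbon before the hindered ortho-iodophenoxide attacks, so that inversion is incomplete. The resulting syn ether would have to be separated, since it leads into the 2,3-cis series; elimination is a further outlet. The fallback separates C–O bond formation from the iodine. It sets out from 13 and the un-iodinated phenol 4, which is less hindered and more nucleophilic. The same inverting etherification (PPh3, DIAD, toluene, 0 °C) should give 2-(benzyloxy)-5-{[(1R,2S)-1-[2,3-bis(benzyloxy)-4-methoxyphenyl]-2-methoxybut-3-en-1-yl]oxy}-1,3-dimethoxybenzene F3. Iodination with NIS (MeCN, 0 °C) is then expected at the two equivalent open positions of ring A, each activated by three ortho/para oxygens and more so than any position of ring B, which returns the route to 14.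

Step 9. The Lewis acid may over-cleave (loss of the 3-, 7- or 4'-methyl group), liberated benzyl cations may alkylate the electron-rich rings, or the benzylic C2–O1 bond may ionise with loss of configuration at C2. The fallback stages the deprotection. It sets out from 17: hydrogenolysis (H2, 10% Pd/C, EtOAc/MeOH, rt) should remove the three benzyl groups under neutral conditions and give (2R,3R)-2-(2,3-dihydroxy-4-methoxyphenyl)-6-hydroxy-3,5,7-trimethoxychroman-4-one F4. The 5-methyl ether alone is then cleaved by AlCl3 in MeCN at rt (chelation between O5 and the C4 carbonyl) with dilute aqueous HCl work-up, arriving at 18.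

**Further compounds**

F1 | step 7 | (2R,3R)-3-[4-(benzyloxy)-2-iodo-3,5-dimethoxyphenoxy]-3-[2,3-bis(benzyloxy)-4-methoxyphenyl]-2-methoxypropanal | COc1ccc([C@@H](Oc2cc(OC)c(OCc3ccccc3)c(OC)c2I)[C@@H](OC)C=O)c(OCc2ccccc2)c1OCc1ccccc1
F2 | step 7 | (2R,3S)-6-(benzyloxy)-2-[2,3-bis(benzyloxy)-4-methoxyphenyl]-3,5,7-trimethoxychroman-4-ol (C4 epimers) | COc1ccc([C@H]2Oc3cc(OC)c(OCc4ccccc4)c(OC)c3C(O)[C@@H]2OC)c(OCc2ccccc2)c1OCc1ccccc1
F3 | step 6 | 2-(benzyloxy)-5-{[(1R,2S)-1-[2,3-bis(benzyloxy)-4-methoxyphenyl]-2-methoxybut-3-en-1-yl]oxy}-1,3-dimethoxybenzene | COc1ccc([C@@H](Oc2cc(OC)c(OCc3ccccc3)c(OC)c2)[C@@H](OC)C=C)c(OCc2ccccc2)c1OCc1ccccc1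
F4 | step 9 | (2R,3R)-2-(2,3-dihydroxy-4-methoxyphenyl)-6-hydroxy-3,5,7-trimethoxychroman-4-one | COc1ccc([C@H]2Oc3cc(OC)c(O)c(OC)c3C(=O)[C@@H]2OC)c(O)c1O
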